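**Plan**

1. Numbering: tetralin C1 (aryl-bearing), C2 (CO2Me), C3 (CH2OH, exocyclic carbon C9), C4 (benzylic CH2); ring A is the fused arene (C4a–C8a), ring B the carbocycle, ring C the pendant aryl group.
2. Retrosynthesis: behind two O-benzyl groups and one O-triisopropylsilyl group, the C1–H and C2–H bonds lead back to a C1=C2 enoate and then to a C1 tertiary carbinol. The C1–C2 bond (with C3–H) is then cut to an acyclic (E)-keto enoate, followed by C3–C4 (benzylzinc plus alkenyl iodide) and C8a–C1 (aryllithium plus Weinreb amide).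
3. Forward: rings A and C are joined at the ketone carbon, the four-carbon enoate is attached at C4, and ring B, the only ring that has to be made, closes at C1–C2.
4. Enabling feature: C3 is the β-carbon of the C2 ester and carries two different methylene arms (ring carbon C4 and exocyclic C9), so it can be created by face-selective hydride addition to an enoate of fixed geometry. The doubly benzylic C1 can begin as a diaryl ketone that the C2 enolate reaches through a six-membered transition state.
5. Stereochemistry: C3 (S) comes from a chiral bisphosphine copper hydride; C1 (R) from hydrogenation of the C1=C2 alkene on the face of the C3 hydrogen; C2 (S) from methoxide equilibration to the trans,trans ester.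

Key step: step 9

Assumption: hydride delivery to the Re face of C3 of the (E)-enoate is assigned to the (S,Rp) antipode of the ferrocenyl bisphosphine by analogy with simpler β,β-disubstituted (E)-enoates; the ligand is the only source of chirality, so its mirror image would be used if this substrate responds in the opposite sense.

**Route**

Step 1
Reactants: 1 6-bromovanillin (2-bromo-4-hydroxy-5-methoxybenzaldehyde)
Product: 2 4-(benzyloxy)-2-bromo-5-methoxybenzaldehyde
Conditions: BnBr, K2CO3, DMF, 60 °C
Reagents that add atoms: benzyl bromide, BrCc1ccccc1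
Why: Williamson ether synthesis, in which the phenoxide formed with K2CO3 displaces bromide from benzyl bromide while the aldehyde and the aryl bromide stay inert.

Step 2
Reactants: 2 4-(benzyloxy)-2-bromo-5-methoxybenzaldehyde
Product: 3 [4-(benzyloxy)-2-bromo-5-methoxyphenyl]methanol
Conditions: NaBH4, MeOH–THF, 0 °C
Reagents that add atoms: none
Why: Borohydride reduction of an aromatic aldehyde to the benzylic alcohol is fast at 0 °C and leaves the aryl bromide and the benzyl ether untouched.

Step 3
Reactants: 4 4-(benzyloxy)-3-methoxybenzoic acid (commercial)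
Product: 6 4-(benzyloxy)-N,3-dimethoxy-N-methylbenzamide, via acyl imidazole 5 (not isolated)
Conditions: 1,1'-carbonyldiimidazole, CH2Cl2, rt; then MeNHOMe·HCl, rt
Reagents that add atoms: N,O-dimethylhydroxylamine hydrochloride, CNOC.Cl
Why: Weinreb amide formation by carbonyldiimidazole activation, in which the acid becomes acyl imidazole 5 and is then acylated onto N,O-dimethylhydroxylamine, the released imidazole taking up the HCl of the amine salt.

Step 4
Reactants: 3 [4-(benzyloxy)-2-bromo-5-methoxyphenyl]methanol; 6 4-(benzyloxy)-N,3-dimethoxy-N-methylbenzamide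
Product: 9 [5-(benzyloxy)-2-(hydroxymethyl)-4-methoxyphenyl][4-(benzyloxy)-3-methoxyphenyl]methanone, via ortho-lithiated benzyl alkoxide 7 (not isolated), via chelated tetrahedral adduct 8 (not isolated)
Conditions: n-BuLi (2.2 equiv), THF, −78 °C; then 6, −78 → 0 °C; aq. NH4Cl
Reagents that add atoms: none
Why: Weinreb ketone synthesis after bromine–lithium exchange, in which the first equivalent of n-BuLi forms the lithium alkoxide, the second exchanges the ortho bromide at −78 °C, and the chelated adduct 8 keeps the ketone masked until the quench so that only one aryl group is transferred and the C8a–C1 bond is formed.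

Step 5
Reactants: 9 [5-(benzyloxy)-2-(hydroxymethyl)-4-methoxyphenyl][4-(benzyloxy)-3-methoxyphenyl]methanone
Product: 10 [5-(benzyloxy)-2-(chloromethyl)-4-methoxyphenyl][4-(benzyloxy)-3-methoxyphenyl]methanone
Conditions: MsCl, Et3N, CH2Cl2, 0 °C → rt
Reagents that add atoms: methanesulfonyl chloride, CS(=O)(=O)Cl
Why: Mesylation with in situ chloride displacement, in which the electron-rich benzylic mesylate is replaced by the chloride released from MsCl while the diaryl ketone is inert, the chloride being preferred to the bromide because it gives less Wurtz coupling in the later zinc insertion.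

Step 6
Reactants: 11 methyl 4-hydroxybut-2-ynoate
Product: 12 methyl (2Z)-4-hydroxy-3-iodobut-2-enoate
Conditions: NaI, AcOH, 70 °C
Reagents that add atoms: sodium iodide, [Na+].[I-]
Why: Hydroiodination of an ynoate, in which iodide adds to the β-carbon and anti protonation gives the (Z)-β-iodo enoate with iodine cis to the ester, so the hydroxymethyl group lies trans to the ester and cannot lactonise.

Step 7
Reactants: 12 methyl (2Z)-4-hydroxy-3-iodobut-2-enoate
Product: 13 methyl (2Z)-3-iodo-4-[(triisopropylsilyl)oxy]but-2-enoate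
Conditions: i-Pr3SiCl, imidazole, DMF, rt
Reagents that add atoms: chlorotriisopropylsilane, CC(C)[Si](Cl)(C(C)C)C(C)C
Why: Silylation of the primary allylic alcohol with a silyl chloride and imidazole, the triisopropylsilyl group being chosen because it has to survive acid in step 10 and methoxide in step 12 and to shield one face of ring B in step 11.

Step 8
Reactants: 10 [5-(benzyloxy)-2-(chloromethyl)-4-methoxyphenyl][4-(benzyloxy)-3-methoxyphenyl]methanone; 13 methyl (2Z)-3-iodo-4-[(triisopropylsilyl)oxy]but-2-enoate
Product: 15 methyl (2E)-3-{[4-(benzyloxy)-2-[4-(benzyloxy)-3-methoxybenzoyl]-5-methoxyphenyl]methyl}-4-[(triisopropylsilyl)oxy]but-2-enoate, via benzylzinc chloride 14 (not isolated)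
Conditions: Zn dust (activated with BrCH2CH2Br/Me3SiCl), LiCl, THF, 25 °C; then 13, Pd(PPh3)4 (3 mol%), THF, rt
Reagents that add atoms: none
Why: Negishi coupling, in which LiCl-promoted zinc insertion turns the benzylic chloride into benzylzinc chloride 14 (tolerant of the diaryl ketone) and zerovalent palladium couples it with the alkenyl iodide with retention of geometry, so the benzyl arm stays cis to the ester, the product is the (E)-enoate and the C3–C4 bond is formed without base.

Step 9
Reactants: 15 methyl (2E)-3-{[4-(benzyloxy)-2-[4-(benzyloxy)-3-methoxybenzoyl]-5-methoxyphenyl]methyl}-4-[(triisopropylsilyl)oxy]but-2-enoate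
Product: 17 methyl (1S,2R,3S)-7-(benzyloxy)-1-[4-(benzyloxy)-3-methoxyphenyl]-1-hydroxy-6-methoxy-3-{[(triisopropylsilyl)oxy]methyl}-1,2,3,4-tetrahydronaphthalene-2-carboxylate, via C1 diethoxymethylsilyl ether 16 (not isolated)
Conditions: Cu(OAc)2·H2O (5 mol%), (S)-1-[(Rp)-2-(diphenylphosphino)ferrocenyl]ethyldi-tert-butylphosphine (5.5 mol%), (EtO)2MeSiH (2 equiv), toluene, −10 °C → rt; then NH4F, MeOH, rt
Reagents that add atoms: none
Why: Cu(OAc)2 and the hydrosilane give a bisphosphine-bound monovalent copper hydride that adds hydride to C3 of the enoate and leaves a copper enolate at C2, which attacks the tethered diaryl ketone carbon C1; silyl transfer from (EtO)2MeSiH to the copper aldolate gives 16 and regenerates the hydride, and the fluoride work-up frees the carbinol. The closest known reaction type is the copper hydride-catalysed enantioselective reductive aldol cyclisation of β,β-disubstituted enones and enoates that carry a pendant ketone. Ring B closes by a 6-(enolexo)-exo-trig attack of C2 on the C1 carbonyl through a chelated chair-like transition state. C3 (S) is set by the ligand, which together with the fixed (E) geometry exposes the Re face of C3 to hydride; C2 (R) and C1 (S) are expected from the chair in which the C3 silyloxymethyl arm is equatorial, the ester ends trans to it and the copper bridge holds the new C1 oxygen cis to the ester, and both centres are erased in step 10. The step needs 1,4-hydride addition to outrun 1,2-reduction of the ketone, which should hold because the ketone is ortho-substituted and deactivated by the para oxygen donors of rings A and C, and because the acetate-derived catalyst contains no alkoxide base that could deconjugate the enoate.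

Step 10
Reactants: 17 methyl (1S,2R,3S)-7-(benzyloxy)-1-[4-(benzyloxy)-3-methoxyphenyl]-1-hydroxy-6-methoxy-3-{[(triisopropylsilyl)oxy]methyl}-1,2,3,4-tetrahydronaphthalene-2-carboxylate
Product: 18 methyl (3S)-7-(benzyloxy)-1-[4-(benzyloxy)-3-methoxyphenyl]-6-methoxy-3-{[(triisopropylsilyl)oxy]methyl}-3,4-dihydronaphthalene-2-carboxylate
Conditions: p-TsOH·H2O (10 mol%), toluene, 50 °C
Reagents that add atoms: none
Why: Acid-catalysed E1 dehydration, in which the tertiary carbinol ionises to a doubly benzylic cation stabilised by the para oxygen substituents of rings A and C and loses its only β-hydrogen (at C2) to give the conjugated C1=C2 enoate, while C3 and the bulky silyl ether are not affected.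

Step 11
Reactants: 18 methyl (3S)-7-(benzyloxy)-1-[4-(benzyloxy)-3-methoxyphenyl]-6-methoxy-3-{[(triisopropylsilyl)oxy]methyl}-3,4-dihydronaphthalene-2-carboxylate
Product: 19 methyl (1R,2R,3S)-7-hydroxy-1-(4-hydroxy-3-methoxyphenyl)-6-methoxy-3-{[(triisopropylsilyl)oxy]methyl}-1,2,3,4-tetrahydronaphthalene-2-carboxylate (all-cis)
Conditions: H2 (4 bar), 10% Pd/C, EtOAc–MeOH, rt
Reagents that add atoms: none
Why: Heterogeneous catalytic hydrogenation with concurrent benzyl ether hydrogenolysis, in which the C3 silyloxymethyl arm (pseudoaxial to avoid allylic strain with the C2 ester) blocks its own face, so both hydrogens add syn from the face of the C3 hydrogen and set C1 (R) and C2 (R), while the two benzyl ethers are cleaved to the phenols.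

Step 12
Reactants: 19 methyl (1R,2R,3S)-7-hydroxy-1-(4-hydroxy-3-methoxyphenyl)-6-methoxy-3-{[(triisopropylsilyl)oxy]methyl}-1,2,3,4-tetrahydronaphthalene-2-carboxylate
Product: 20 methyl (1R,2S,3S)-7-hydroxy-1-(4-hydroxy-3-methoxyphenyl)-6-methoxy-3-{[(triisopropylsilyl)oxy]methyl}-1,2,3,4-tetrahydronaphthalene-2-carboxylate
Conditions: NaOMe (5 equiv), MeOH, 65 °C, Ar; then AcOH
Reagents that add atoms: none
Why: Base-mediated epimerisation through the ester enolate, in which C2 is the only acidic stereocentre and equilibration relieves the 1,2-cis and 2,3-cis interactions to give the trans,trans ester (C2 S) with all three substituents pseudoequatorial, exchange with methoxide being degenerate for a methyl ester.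

Step 13
Reactants: 20 methyl (1R,2S,3S)-7-hydroxy-1-(4-hydroxy-3-methoxyphenyl)-6-methoxy-3-{[(triisopropylsilyl)oxy]methyl}-1,2,3,4-tetrahydronaphthalene-2-carboxylate
Product: 21 methyl (1R,2S,3S)-7-hydroxy-1-(4-hydroxy-3-methoxyphenyl)-3-(hydroxymethyl)-6-methoxy-1,2,3,4-tetrahydronaphthalene-2-carboxylate (target)
Conditions: HF·pyridine, pyridine, THF, 0 °C → rt
Reagents that add atoms: none
Why: Fluoride-mediated desilylation, in which buffered HF·pyridine cleaves the Si–O bond without forming an alkoxide, so the freed C3 hydroxymethyl group should not close onto the trans C2 ester and no stereocentre is touched.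

**Compound list**

1 | 6-bromovanillin (2-bromo-4-hydroxy-5-methoxybenzaldehyde) | COc1cc(C=O)c(Br)cc1O | starting material
2 | 4-(benzyloxy)-2-bromo-5-methoxybenzaldehyde | COc1cc(C=O)c(Br)cc1OCc1ccccc1 | intermediate
3 | [4-(benzyloxy)-2-bromo-5-methoxyphenyl]methanol | COc1cc(CO)c(Br)cc1OCc1ccccc1 | intermediate
4 | 4-(benzyloxy)-3-methoxybenzoic acid | COc1cc(C(=O)O)ccc1OCc1ccccc1 | starting material
5 | [4-(benzyloxy)-3-methoxyphenyl](1H-imidazol-1-yl)methanone | COc1cc(C(=O)n2ccnc2)ccc1OCc1ccccc1 | intermediate (not isolated)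
6 | 4-(benzyloxy)-N,3-dimethoxy-N-methylbenzamide | COc1cc(C(=O)N(C)OC)ccc1OCc1ccccc1 | intermediate
7 | lithium [4-(benzyloxy)-2-lithio-5-methoxyphenyl]methoxide | [Li]OCc1cc(OC)c(OCc2ccccc2)cc1[Li] | intermediate (not isolated)
8 | dilithium salt of the tetrahedral adduct of 7 with 6 (C–OLi, N(OMe)Me, CH2OLi) | [Li]OCc1cc(OC)c(OCc2ccccc2)cc1C(O[Li])(N(C)OC)c1ccc(OCc2ccccc2)c(OC)c1 | intermediate (not isolated)
9 | [5-(benzyloxy)-2-(hydroxymethyl)-4-methoxyphenyl][4-(benzyloxy)-3-methoxyphenyl]methanone | OCc1cc(OC)c(OCc2ccccc2)cc1C(=O)c1ccc(OCc2ccccc2)c(OC)c1 | intermediate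
10 | [5-(benzyloxy)-2-(chloromethyl)-4-methoxyphenyl][4-(benzyloxy)-3-methoxyphenyl]methanone | ClCc1cc(OC)c(OCc2ccccc2)cc1C(=O)c1ccc(OCc2ccccc2)c(OC)c1 | intermediate
11 | methyl 4-hydroxybut-2-ynoate | COC(=O)C#CCO | starting material
12 | methyl (2Z)-4-hydroxy-3-iodobut-2-enoate | COC(=O)/C=C(\I)CO | intermediate
13 | methyl (2Z)-3-iodo-4-[(triisopropylsilyl)oxy]but-2-enoate | COC(=O)/C=C(\I)CO[Si](C(C)C)(C(C)C)C(C)C | intermediate
14 | {[4-(benzyloxy)-2-[4-(benzyloxy)-3-methoxybenzoyl]-5-methoxyphenyl]methyl}zinc chloride | Cl[Zn]Cc1cc(OC)c(OCc2ccccc2)cc1C(=O)c1ccc(OCc2ccccc2)c(OC)c1 | intermediate (not isolated)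
15 | methyl (2E)-3-{[4-(benzyloxy)-2-[4-(benzyloxy)-3-methoxybenzoyl]-5-methoxyphenyl]methyl}-4-[(triisopropylsilyl)oxy]but-2-enoate | COC(=O)/C=C(/CO[Si](C(C)C)(C(C)C)C(C)C)Cc1cc(OC)c(OCc2ccccc2)cc1C(=O)c1ccc(OCc2ccccc2)c(OC)c1 | intermediate (key-step precursor)
16 | methyl (1S,2R,3S)-7-(benzyloxy)-1-[4-(benzyloxy)-3-methoxyphenyl]-1-{[diethoxy(methyl)silyl]oxy}-6-methoxy-3-{[(triisopropylsilyl)oxy]methyl}-1,2,3,4-tetrahydronaphthalene-2-carboxylate | COC(=O)[C@@H]1[C@@H](CO[Si](C(C)C)(C(C)C)C(C)C)Cc2cc(OC)c(OCc3ccccc3)cc2[C@@]1(O[Si](C)(OCC)OCC)c1ccc(OCc3ccccc3)c(OC)c1 | intermediate (not isolated)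
17 | methyl (1S,2R,3S)-7-(benzyloxy)-1-[4-(benzyloxy)-3-methoxyphenyl]-1-hydroxy-6-methoxy-3-{[(triisopropylsilyl)oxy]methyl}-1,2,3,4-tetrahydronaphthalene-2-carboxylate | COC(=O)[C@@H]1[C@@H](CO[Si](C(C)C)(C(C)C)C(C)C)Cc2cc(OC)c(OCc3ccccc3)cc2[C@@]1(O)c1ccc(OCc3ccccc3)c(OC)c1 | intermediate (key-step product)
18 | methyl (3S)-7-(benzyloxy)-1-[4-(benzyloxy)-3-methoxyphenyl]-6-methoxy-3-{[(triisopropylsilyl)oxy]methyl}-3,4-dihydronaphthalene-2-carboxylate | COC(=O)C1=C(c2ccc(OCc3ccccc3)c(OC)c2)c2cc(OCc3ccccc3)c(OC)cc2C[C@@H]1CO[Si](C(C)C)(C(C)C)C(C)C | intermediate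
19 | methyl (1R,2R,3S)-7-hydroxy-1-(4-hydroxy-3-methoxyphenyl)-6-methoxy-3-{[(triisopropylsilyl)oxy]methyl}-1,2,3,4-tetrahydronaphthalene-2-carboxylate | COC(=O)[C@H]1[C@@H](CO[Si](C(C)C)(C(C)C)C(C)C)Cc2cc(OC)c(O)cc2[C@H]1c1ccc(O)c(OC)c1 | intermediate
20 | methyl (1R,2S,3S)-7-hydroxy-1-(4-hydroxy-3-methoxyphenyl)-6-methoxy-3-{[(triisopropylsilyl)oxy]methyl}-1,2,3,4-tetrahydronaphthalene-2-carboxylate | COC(=O)[C@@H]1[C@@H](CO[Si](C(C)C)(C(C)C)C(C)C)Cc2cc(OC)c(O)cc2[C@H]1c1ccc(O)c(OC)c1 | intermediate
21 | methyl (1R,2S,3S)-7-hydroxy-1-(4-hydroxy-3-methoxyphenyl)-3-(hydroxymethyl)-6-methoxy-1,2,3,4-tetrahydronaphthalene-2-carboxylate | COC(=O)[C@@H]1[C@@H](CO)Cc2cc(OC)c(O)cc2[C@H]1c1ccc(O)c(OC)c1 | target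

**Step count and risks**

Total step count: 13. Longest linear sequence: 10 steps (1, 2, 4, 5, 8, 9, 10, 11, 12, 13) from 6-bromovanillin; steps 3, 6 and 7 prepare the two coupling partners.

Steps most likely to fail:

Step 9. The hydride may reduce the diaryl ketone in competition with the enoate, or the copper enolate may be silylated or protonated before it closes on the hindered, electron-rich ketone, so that reduction and ring closure come apart. The fallback separates the two events and sets out from 15. The same Cu(OAc)2·H2O/ferrocenyl bisphosphine catalyst would be run with polymethylhydrosiloxane and t-BuOH in toluene at 0 °C as a plain asymmetric conjugate reduction, the alcohol intercepting the enolate. This should give the saturated keto ester methyl (3S)-3-{[4-(benzyloxy)-2-[4-(benzyloxy)-3-methoxybenzoyl]-5-methoxyphenyl]methyl}-4-[(triisopropylsilyl)oxy]butanoate F1. Deprotonation of the ester with LiN(i-Pr)2 in THF at −78 °C and intramolecular lithium aldol addition to the ketone, quenched cold with AcOH, would then close ring B and come back to the route at 17. Any C1/C2 epimers of 17 converge in step 10.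

Step 11. Hydrogen may be delivered with poor facial selectivity, or the tetrasubstituted alkene may saturate so slowly that it disproportionates on the palladium surface towards the naphthalene. The fallback sets out from 18 and replaces surface hydrogenation by electron-transfer conjugate reduction with Mg turnings in MeOH at rt. Kinetic protonation at C1 should occur anti to the C9 arm, and the Mg(OMe)2 formed equilibrates C2, which should give the benzyl-protected trans,trans ester methyl (1R,2S,3S)-7-(benzyloxy)-1-[4-(benzyloxy)-3-methoxyphenyl]-6-methoxy-3-{[(triisopropylsilyl)oxy]methyl}-1,2,3,4-tetrahydronaphthalene-2-carboxylate F2. Hydrogenolysis of the two benzyl ethers (H2, 1 bar, 10% Pd/C, EtOAc), now with no alkene to reduce, comes back to the route at 20.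

Step 4. Bromine–lithium exchange may stay incomplete, or the aryllithium may be quenched by proton transfer within the poorly soluble lithium alkoxide, and the basic aryllithium may strip the N-methoxy group from the Weinreb amide instead of adding to it. The fallback sets out from 3 and masks the hydroxyl group and changes the electrophile. Silylation (t-BuMe2SiCl, imidazole, DMF) would give {[4-(benzyloxy)-2-bromo-5-methoxyphenyl]methoxy}(tert-butyl)dimethylsilane F3. Exchange with n-BuLi (1.1 equiv, THF, −78 °C) and addition to commercial 4-(benzyloxy)-3-methoxybenzaldehyde (COc1cc(C=O)ccc1OCc1ccccc1) would give the racemic diaryl carbinol [5-(benzyloxy)-2-{[(tert-butyldimethylsilyl)oxy]methyl}-4-methoxyphenyl][4-(benzyloxy)-3-methoxyphenyl]methanol F4. Oxidation with MnO2 in CH2Cl2 would give the ketone [5-(benzyloxy)-2-{[(tert-butyldimethylsilyl)oxy]methyl}-4-methoxyphenyl][4-(benzyloxy)-3-methoxyphenyl]methanone F5. Desilylation with HF·pyridine in THF comes back to the route at 9.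

Further compounds
F1 | step 9 | methyl (3S)-3-{[4-(benzyloxy)-2-[4-(benzyloxy)-3-methoxybenzoyl]-5-methoxyphenyl]methyl}-4-[(triisopropylsilyl)oxy]butanoate | COC(=O)C[C@@H](CO[Si](C(C)C)(C(C)C)C(C)C)Cc1cc(OC)c(OCc2ccccc2)cc1C(=O)c1ccc(OCc2ccccc2)c(OC)c1
F2 | step 11 | methyl (1R,2S,3S)-7-(benzyloxy)-1-[4-(benzyloxy)-3-methoxyphenyl]-6-methoxy-3-{[(triisopropylsilyl)oxy]methyl}-1,2,3,4-tetrahydronaphthalene-2-carboxylate | COC(=O)[C@@H]1[C@@H](CO[Si](C(C)C)(C(C)C)C(C)C)Cc2cc(OC)c(OCc3ccccc3)cc2[C@H]1c1ccc(OCc3ccccc3)c(OC)c1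
F3 | step 4 | {[4-(benzyloxy)-2-bromo-5-methoxyphenyl]methoxy}(tert-butyl)dimethylsilane | COc1cc(CO[Si](C)(C)C(C)(C)C)c(Br)cc1OCc1ccccc1
F4 | step 4 | [5-(benzyloxy)-2-{[(tert-butyldimethylsilyl)oxy]methyl}-4-methoxyphenyl][4-(benzyloxy)-3-methoxyphenyl]methanol (racemic) | COc1cc(CO[Si](C)(C)C(C)(C)C)c(C(O)c2ccc(OCc3ccccc3)c(OC)c2)cc1OCc1ccccc1
F5 | step 4 | [5-(benzyloxy)-2-{[(tert-butyldimethylsilyl)oxy]methyl}-4-methoxyphenyl][4-(benzyloxy)-3-methoxyphenyl]methanone | COc1cc(CO[Si](C)(C)C(C)(C)C)c(C(=O)c2ccc(OCc3ccccc3)c(OC)c2)cc1OCc1ccccc1
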